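**Plan**

- Retrosynthesis: the three O–benzyl bonds are cut first. The depside ester is then cut between its single-bonded oxygen and C4′ of ring B, not at the acyl carbon, which gives a ring A carboxylate and a ring B aryl bromide.
- Feature used: the ester carbonyl on C1 of ring A lies between the C2 oxygen and the C6 2-oxononyl chain. An activated acyl at C1 is therefore hindered and is trapped by the chain ketone as a 3-heptylisocoumarin. The O–C4′ bond, para to the C1′ carboxyl of ring B (C2′ OH, C6′ CH3), can be made instead with the carboxylate as nucleophile.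
- Ring A is cut further at the bond between the C6 benzylic CH2 and the ketone carbon (toluic acid dianion plus an octanoyl Weinreb amide) and goes back to methyl orsellinate. Ring B is cut at C2′–O (fluoride displacement) and goes back to 4-bromo-2-fluoro-6-methylbenzoic acid.
- Forward: the chain is joined to ring A and the keto acid is isolated as its isocoumarin (the only ring made, step 5). KOH reopens it to the potassium salt (step 6), which is coupled with the ring B bromide; hydrogenolysis ends the route.
- Stereochemistry: the target has no stereocenter and no configured double bond, so none has to be set.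

Key step: step 9

Remark: salt 11 is taken to be the open-chain keto carboxylate, because the cyclic lactol tautomer needs the protonated acid.

**Route**

Step 1
Reactants: 1 methyl orsellinate (methyl 2,4-dihydroxy-6-methylbenzoate)
Product: 2 methyl 2-hydroxy-4-methoxy-6-methylbenzoate
Conditions: MeI (1.05 equiv), K2CO3 (1.2 equiv), acetone, reflux
Reagents that add atoms: iodomethane, CI
Why: The C2 hydroxyl is held in a hydrogen bond to the ester carbonyl, so a Williamson etherification with one equivalent of iodomethane and a weak base should alkylate only the C4 hydroxyl.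

Step 2
Reactants: 2 methyl 2-hydroxy-4-methoxy-6-methylbenzoate
Product: 3 methyl 2-(benzyloxy)-4-methoxy-6-methylbenzoate
Conditions: BnBr (1.3 equiv), K2CO3 (2 equiv), DMF, 70 °C
Reagents that add atoms: benzyl bromide, BrCc1ccccc1
Why: With the C4 oxygen capped, the remaining chelated phenol should undergo Williamson benzylation once a dipolar solvent and heat are used.

Step 3
Reactants: 3 methyl 2-(benzyloxy)-4-methoxy-6-methylbenzoate
Product: 4 2-(benzyloxy)-4-methoxy-6-methylbenzoic acid
Conditions: KOH (10 equiv), EtOH/H2O (2:1), reflux; then 1 M HCl, 0 °C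
Reagents that add atoms: potassium hydroxide, [K+].[OH-]
Why: Saponification of the hindered 2,6-disubstituted methyl ester needs hot concentrated hydroxide, which is harmless at this stage because no enolizable ketone is yet present that could attack the ester in a Claisen-type condensation.

Step 4
Reactants: 5 octanoyl chloride
Product: 6 N-methoxy-N-methyloctanamide
Conditions: MeNHOMe·HCl (1.1 equiv), Et3N (2.2 equiv), CH2Cl2, 0 °C → rt
Reagents that add atoms: N,O-dimethylhydroxylamine hydrochloride, CNOC.Cl
Why: N-Acylation of N,O-dimethylhydroxylamine by an acid chloride (Weinreb amide formation) is routine.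

Step 5
Reactants: 4 2-(benzyloxy)-4-methoxy-6-methylbenzoic acid; 6 N-methoxy-N-methyloctanamide
Product: 10 8-(benzyloxy)-3-heptyl-6-methoxy-1H-isochromen-1-one, via dilithiated toluic acid 7 (not isolated), via lithium aminal adduct 8 (not isolated), via keto acid 9 (not isolated)
Conditions: LiN(iPr)2 (2.2 equiv), THF, −78 → 0 °C; 6 (1.2 equiv), −78 → 0 °C; 1 M HCl; crude 9, Ac2O, 100 °C; aqueous NaHCO3 wash
Reagents that add atoms: none
Why: Two equivalents of LiN(iPr)2 should convert the ortho-toluic acid into its carboxylate/benzylic dianion (lateral lithiation), which adds once to the Weinreb amide because the chelated tetrahedral adduct persists until the acid quench (Weinreb ketone synthesis); acetic anhydride then closes the crude keto acid through its mixed anhydride and the ketone enol to the neutral enol lactone, which a bicarbonate wash separates from unreacted acid 4.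

Step 6
Reactants: 10 8-(benzyloxy)-3-heptyl-6-methoxy-1H-isochromen-1-one
Product: 11 potassium 2-(benzyloxy)-4-methoxy-6-(2-oxononyl)benzoate
Conditions: KOH (1.0 equiv), THF/H2O (1:1), 60 °C; evaporation, drying by toluene azeotrope, trituration with Et2O
Reagents that add atoms: potassium hydroxide, [K+].[OH-]
Why: Alkaline ring opening of a 3-alkylisocoumarin (lactone hydrolysis, then enol-to-ketone tautomerization) is a classical entry to 2-(2-oxoalkyl)benzoates, and with one equivalent of KOH in an alcohol-free medium the lactone simply takes up the base and should give the potassium salt directly, free of excess hydroxide.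

Step 7
Reactants: 12 4-bromo-2-fluoro-6-methylbenzoic acid
Product: 13 benzyl 4-bromo-2-fluoro-6-methylbenzoate
Conditions: BnBr (1.1 equiv), K2CO3 (1.5 equiv), DMF, rt
Reagents that add atoms: benzyl bromide, BrCc1ccccc1
Why: O-Alkylation of the carboxylate (SN2 at the benzylic carbon of the reagent) is not slowed by the two ortho substituents, since the hindered carboxyl carbon is not attacked.

Step 8
Reactants: 13 benzyl 4-bromo-2-fluoro-6-methylbenzoate
Product: 14 benzyl 2-(benzyloxy)-4-bromo-6-methylbenzoate
Conditions: BnOH (1.2 equiv), NaH (1.2 equiv), THF/DMF, 0 °C → rt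
Reagents that add atoms: benzyl alcohol, OCc1ccccc1
Why: In this nucleophilic aromatic substitution, fluoride ortho to the ester should be displaced by benzyl oxide through a Meisenheimer adduct much faster than bromide para to it, and any attack of benzyl oxide on the benzyl ester carbonyl is a degenerate transesterification.

Step 9
Reactants: 11 potassium 2-(benzyloxy)-4-methoxy-6-(2-oxononyl)benzoate; 14 benzyl 2-(benzyloxy)-4-bromo-6-methylbenzoate
Product: 15 benzyl 2-(benzyloxy)-4-{[2-(benzyloxy)-4-methoxy-6-(2-oxononyl)benzoyl]oxy}-6-methylbenzoate
Conditions: 11 (1.0 equiv), 14 (1.5 equiv), NiBr2·glyme (10 mol %), 4,4′-di-tert-butyl-2,2′-bipyridine (12 mol %), nBu4NBr (0.1 M), dry DMA, undivided cell, graphite anode, nickel-foam cathode, constant current (about 4 mA), rt, argon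
Reagents that add atoms: none
Why: Cathodic reduction of the divalent nickel bipyridine complex gives low-valent nickel, which inserts into the C4′–Br bond of 14 (activated by the para benzyl ester and free of ortho substituents); the divalent arylnickel bromide exchanges bromide for carboxylate 11 and is oxidized at the anode to a trivalent arylnickel carboxylate, whose reductive elimination forms the O–C4′ bond and returns monovalent nickel to the cycle. The closest known reaction type is the nickel-catalyzed O-arylation of carboxylic acids with aryl bromides under electrochemical or photoredox drive, applied here to a 2,6-disubstituted benzoate. No ring closes and no stereocenter forms. Because the carboxyl carbon of ring A never becomes an acyl electrophile, its two ortho substituents only have to let the oxygen reach nickel, and the chain ketone has nothing to cyclize onto. The step needs O-arylation of the carboxylate in preference to α-arylation of the ketone, arylation of a phenol and hydrodebromination: the preformed salt makes an added base unnecessary so no enolate is present, both phenols are benzyl ethers, and dry DMA at low current density should limit proton-induced loss of bromine.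

Step 10
Reactants: 15 benzyl 2-(benzyloxy)-4-{[2-(benzyloxy)-4-methoxy-6-(2-oxononyl)benzoyl]oxy}-6-methylbenzoate
Product: 16 2-hydroxy-4-{[2-hydroxy-4-methoxy-6-(2-oxononyl)benzoyl]oxy}-6-methylbenzoic acid (CNP0320117.0)
Conditions: H2 (1 atm), 10% Pd/C, EtOAc, rt
Reagents that add atoms: none
Why: Hydrogenolysis of the two benzyl ethers and the benzyl ester over Pd/C in a non-nucleophilic solvent is the standard last step for depsides, and the aryl ester and the dialkyl ketone should not be reduced under one atmosphere of hydrogen at room temperature.

**Compound list**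

1 | methyl orsellinate (methyl 2,4-dihydroxy-6-methylbenzoate) | COC(=O)c1c(C)cc(O)cc1O | starting material
2 | methyl 2-hydroxy-4-methoxy-6-methylbenzoate | COC(=O)c1c(C)cc(OC)cc1O | intermediate
3 | methyl 2-(benzyloxy)-4-methoxy-6-methylbenzoate | COC(=O)c1c(C)cc(OC)cc1OCc1ccccc1 | intermediate
4 | 2-(benzyloxy)-4-methoxy-6-methylbenzoic acid | Cc1cc(OC)cc(OCc2ccccc2)c1C(=O)O | intermediate
5 | octanoyl chloride | CCCCCCCC(Cl)=O | starting material
6 | N-methoxy-N-methyloctanamide | CCCCCCCC(=O)N(C)OC | intermediate
7 | lithium 2-(benzyloxy)-6-(lithiomethyl)-4-methoxybenzoate (formed in the flask, not isolated) | [Li]Cc1cc(OC)cc(OCc2ccccc2)c1C(=O)O[Li] | intermediate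
8 | dilithium salt of 2-(benzyloxy)-6-[2-hydroxy-2-(methoxy(methyl)amino)nonyl]-4-methoxybenzoic acid (racemic at the transient aminal carbon; formed in the flask, not isolated) | CCCCCCCC(O[Li])(Cc1cc(OC)cc(OCc2ccccc2)c1C(=O)O[Li])N(C)OC | intermediate
9 | 2-(benzyloxy)-4-methoxy-6-(2-oxononyl)benzoic acid (crude, not isolated) | CCCCCCCC(=O)Cc1cc(OC)cc(OCc2ccccc2)c1C(=O)O | intermediate
10 | 8-(benzyloxy)-3-heptyl-6-methoxy-1H-isochromen-1-one | CCCCCCCC1=Cc2cc(OC)cc(OCc3ccccc3)c2C(=O)O1 | intermediate
11 | potassium 2-(benzyloxy)-4-methoxy-6-(2-oxononyl)benzoate | CCCCCCCC(=O)Cc1cc(OC)cc(OCc2ccccc2)c1C(=O)[O-].[K+] | intermediate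
12 | 4-bromo-2-fluoro-6-methylbenzoic acid | Cc1cc(Br)cc(F)c1C(=O)O | starting material
13 | benzyl 4-bromo-2-fluoro-6-methylbenzoate | Cc1cc(Br)cc(F)c1C(=O)OCc1ccccc1 | intermediate
14 | benzyl 2-(benzyloxy)-4-bromo-6-methylbenzoate | Cc1cc(Br)cc(OCc2ccccc2)c1C(=O)OCc1ccccc1 | intermediate
15 | benzyl 2-(benzyloxy)-4-{[2-(benzyloxy)-4-methoxy-6-(2-oxononyl)benzoyl]oxy}-6-methylbenzoate | CCCCCCCC(=O)Cc1cc(OC)cc(OCc2ccccc2)c1C(=O)Oc1cc(C)c(C(=O)OCc2ccccc2)c(OCc2ccccc2)c1 | intermediate
16 | 2-hydroxy-4-{[2-hydroxy-4-methoxy-6-(2-oxononyl)benzoyl]oxy}-6-methylbenzoic acid | CCCCCCCC(=O)Cc1cc(OC)cc(O)c1C(=O)Oc1cc(C)c(C(=O)O)c(O)c1 | target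

**Step count**

Total: 10 steps. Longest linear sequence: 7 steps (steps 1, 2, 3, 5, 6, 9, 10 from methyl orsellinate).

**Steps most likely to fail**

1. Step 9. The hindered 2,6-disubstituted carboxylate may exchange onto nickel and undergo reductive elimination too slowly. Protodebromination and biaryl homocoupling of the bromide would then consume the electrophile, and the sparingly soluble potassium salt may passivate the electrodes.

   Fallback: same O–C4′ bond, made by metal-free ligand coupling at trivalent iodine. It sets out from bromide 14 and comes back at 15.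
   - An aromatic Finkelstein reaction on 14 (CuI, NaI, trans-N,N′-dimethylcyclohexane-1,2-diamine, dioxane, 110 °C) would give benzyl 2-(benzyloxy)-4-iodo-6-methylbenzoate F1.
   - Oxidation of F1 with mCPBA and TsOH·H2O in MeCN would give benzyl 2-(benzyloxy)-4-[hydroxy(tosyloxy)iodo]-6-methylbenzoate F2, not isolated.
   - Addition of 1,3,5-trimethoxybenzene to F2 would give [3-(benzyloxy)-4-(benzyloxycarbonyl)-5-methylphenyl](2,4,6-trimethoxyphenyl)iodonium tosylate F3.
   - Heating F3 with salt 11 in toluene at about 100 °C should place the carboxylate on iodine and couple it with the more electron-poor ring B aryl group. The electron-rich trimethoxyphenyl group leaves as its iodide, and 15 results.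

2. Step 8. The ester is twisted out of the ring plane by its two ortho neighbours and may stabilize the Meisenheimer adduct poorly. Fluoride displacement would then be slow, and SN2 attack of benzyl oxide at the benzylic carbon of the ester (loss of the ester as carboxylate) could overtake it.

   Fallback: substitution at the carboxylate level, where no ester can be lost. It sets out from acid 12 and comes back at 14.
   - Acid 12 is heated with sodium benzyl oxide (3 equiv, from BnOH and NaH) in 1,3-dimethyl-2-imidazolidinone at about 120 °C. Displacement of fluoride ortho to a carboxylate by oxygen nucleophiles is known under such forcing conditions.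
   - Acidification would give 2-(benzyloxy)-4-bromo-6-methylbenzoic acid F4.
   - Benzylation of F4 under the conditions of step 7 (BnBr, K2CO3, DMF) gives 14.

3. Step 5. Lateral deprotonation of the carboxylate may be incomplete. The benzylic CH2 of the ether may be deprotonated instead and undergo Wittig rearrangement, and excess amide base may fragment the Weinreb amide.

   Fallback: acylation at the ester level, where the toluate monoanion forms more easily, and ester cleavage without base. It sets out from ester 3 and comes back at keto acid 9, which is closed with Ac2O to 10 as in the second half of step 5.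
   - LiN(iPr)2 (1.1 equiv, THF, −78 °C) would convert 3 into methyl 2-(benzyloxy)-6-(lithiomethyl)-4-methoxybenzoate F5, not isolated.
   - F5 adds to amide 6 to give the lithium salt of methyl 2-(benzyloxy)-6-[2-hydroxy-2-(methoxy(methyl)amino)nonyl]-4-methoxybenzoate F6, not isolated.
   - Quenching with dilute HCl collapses F6 to methyl 2-(benzyloxy)-4-methoxy-6-(2-oxononyl)benzoate F7.
   - LiI in refluxing pyridine cleaves the hindered methyl ester of F7 by SN2 attack of iodide at the methyl group, giving lithium 2-(benzyloxy)-4-methoxy-6-(2-oxononyl)benzoate F8. No enolate is formed, so the ketone cannot condense onto the ester.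
   - Acidification of F8 gives 9.

**Further compounds**

F1 | step 9 | benzyl 2-(benzyloxy)-4-iodo-6-methylbenzoate | Cc1cc(I)cc(OCc2ccccc2)c1C(=O)OCc1ccccc1
F2 | step 9 | benzyl 2-(benzyloxy)-4-[hydroxy(tosyloxy)iodo]-6-methylbenzoate | Cc1cc(I(O)OS(=O)(=O)c2ccc(C)cc2)cc(OCc2ccccc2)c1C(=O)OCc1ccccc1
F3 | step 9 | [3-(benzyloxy)-4-(benzyloxycarbonyl)-5-methylphenyl](2,4,6-trimethoxyphenyl)iodonium tosylate | Cc1cc([I+]c2c(OC)cc(OC)cc2OC)cc(OCc2ccccc2)c1C(=O)OCc1ccccc1.Cc1ccc(S(=O)(=O)[O-])cc1
F4 | step 8 | 2-(benzyloxy)-4-bromo-6-methylbenzoic acid | Cc1cc(Br)cc(OCc2ccccc2)c1C(=O)O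
F5 | step 5 | methyl 2-(benzyloxy)-6-(lithiomethyl)-4-methoxybenzoate | [Li]Cc1cc(OC)cc(OCc2ccccc2)c1C(=O)OC
F6 | step 5 | lithium salt of methyl 2-(benzyloxy)-6-[2-hydroxy-2-(methoxy(methyl)amino)nonyl]-4-methoxybenzoate (racemic) | CCCCCCCC(O[Li])(Cc1cc(OC)cc(OCc2ccccc2)c1C(=O)OC)N(C)OC
F7 | step 5 | methyl 2-(benzyloxy)-4-methoxy-6-(2-oxononyl)benzoate | CCCCCCCC(=O)Cc1cc(OC)cc(OCc2ccccc2)c1C(=O)OC
F8 | step 5 | lithium 2-(benzyloxy)-4-methoxy-6-(2-oxononyl)benzoate | CCCCCCCC(=O)Cc1cc(OC)cc(OCc2ccccc2)c1C(=O)[O-].[Li+]
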